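Retrosynthesis: remove three benzyl ethers. Cut flavanone ring A at C4a–C5 and C8–C8a (Diels–Alder/aromatisation), flavanone ring C at C2–C3 and O1–C8a (hetero-Diels–Alder), and the interflavonoid ether at O–C4' (SNAr). The flavonol goes back through flavone and chalcone to 2,4,6-trihydroxyacetophenone.
Enabling feature: flavanone C2 carries O1, C3H2 and an aryl group, so it is the carbonyl carbon of an aryl aldehyde, and O1–C8a=C4a–C4(=O)–C3 is the skeleton of a 1-methoxy-3-silyloxybutadiene. Ring C can therefore stand alone as a 2-aryl-2,3-dihydro-4H-pyran-4-one whose C5=C6 bond (future C4a=C8a) is free to receive ring A.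
Forward order: chromone ring of the flavonol, diaryl ether, flavanone ring C, flavanone ring A, global debenzylation.
Ring A: pyranone C5 is armed with a phenylsulfinyl group rather than a halogen. It activates the vinylogous ester as a dienophile and leaves by thermal syn-elimination, which fits the cis adduct and needs no base.
Stereochemistry: C2, the only stereocentre, is set by (S)-BINOL/Ti(OiPr)4 in the hetero-Diels–Alder step. Every later step is neutral, acidic or uses only a tertiary amine at low temperature, so C3 enolisation with retro-oxa-Michael opening is not expected.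

Key step: step 6

Abbreviation: ArK = 4-{[5,7-bis(benzyloxy)-2-[4-(benzyloxy)phenyl]-4-oxo-4H-chromen-3-yl]oxy}phenyl, the para-phenylene ring carrying the tri-O-benzylkaempferol unit through its O-3.
Remark: (S)-BINOL is assigned as the ligand for Si-face attack (2S) by analogy with BINOL–titanium allylations and aldol additions to aryl aldehydes. The sense is to be verified on the dihydropyranone, and the antipodal ligand taken if it proves opposite.

Step 1
Reactants: 1 2,4,6-trihydroxyacetophenone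
Product: 2 1-[2,4-bis(benzyloxy)-6-hydroxyphenyl]ethanone
Conditions: BnBr (2.05 equiv), K2CO3, DMF, rt
Reagents that add atoms: benzyl bromide, SMILES BrCc1ccccc1
Why: Williamson etherification in which two phenols are alkylated, while the last ortho-hydroxyl is hydrogen-bonded to the acetyl group, is far less nucleophilic and stays free for the later ring closure.

Step 2
Reactants: 2 1-[2,4-bis(benzyloxy)-6-hydroxyphenyl]ethanone; 3 4-(benzyloxy)benzaldehyde
Product: 4 (E)-1-[2,4-bis(benzyloxy)-6-hydroxyphenyl]-3-[4-(benzyloxy)phenyl]prop-2-en-1-one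
Conditions: KOH (aq), EtOH, rt
Reagents that add atoms: none
Why: Claisen–Schmidt condensation of the methyl ketone enolate with a non-enolisable aldehyde, with dehydration giving the conjugated (E)-alkene.

Step 3
Reactants: 4 (E)-chalcone
Product: 5 5,7-bis(benzyloxy)-2-[4-(benzyloxy)phenyl]-4H-chromen-4-one (tri-O-benzylapigenin)
Conditions: I2 (10 mol%), DMSO, 130 °C
Reagents that add atoms: none
Why: Iodine-catalysed oxidative cyclisation of a 2'-hydroxychalcone in DMSO, a standard flavone synthesis in which DMSO is the terminal oxidant and aryl benzyl ethers are tolerated.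

Step 4
Reactants: 5 tri-O-benzylapigenin
Product: 7 5,7-bis(benzyloxy)-2-[4-(benzyloxy)phenyl]-3-hydroxy-4H-chromen-4-one (5,7,4'-tri-O-benzylkaempferol), via flavone epoxide 6 (not isolated)
Conditions: dimethyldioxirane (acetone solution), CH2Cl2, 0 °C to rt; then p-TsOH (cat.), CH2Cl2, rt
Reagents that add atoms: dimethyldioxirane, SMILES CC1(C)OO1
Why: Epoxidation of the flavone C2=C3 enol-ether bond, followed by acid-catalysed opening at C2 and loss of the C3 proton, is an established flavone-to-flavonol oxidation that avoids the aurone formation seen in the Algar–Flynn–Oyamada reaction of 6'-alkoxychalcones.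

Step 5
Reactants: 7 5,7,4'-tri-O-benzylkaempferol; 8 4-fluorobenzaldehyde
Product: 9 4-{[5,7-bis(benzyloxy)-2-[4-(benzyloxy)phenyl]-4-oxo-4H-chromen-3-yl]oxy}benzaldehyde (ArK–CHO)
Conditions: K2CO3, DMF, 100 °C, argon
Reagents that add atoms: none
Why: SNAr diaryl ether synthesis in which the enolic 3-OH, the only acidic site of 7, displaces fluoride para to the formyl group as its potassium salt through a Meisenheimer adduct, with argon protecting the flavonolate from oxygenative ring cleavage.

Step 6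
Reactants: 9 ArK–CHO; 10 (E)-1-methoxy-3-(trimethylsilyloxy)buta-1,3-diene
Product: 12 (S)-2-ArK-2,3-dihydro-4H-pyran-4-one, via aldol adduct 11 (not isolated)
Conditions: (S)-BINOL (22 mol%), Ti(OiPr)4 (20 mol%), 4 Å MS, toluene/CH2Cl2, −20 to 0 °C; then CF3CO2H, CH2Cl2, 0 °C
Reagents that add atoms: none
Why: The binaphtholate of tetravalent titanium binds the formyl oxygen of 9, and the CH2 terminus of 10 attacks the carbonyl carbon (new C2–C3 bond) in a Mukaiyama-aldol-type, formally [4+2] process that turns over by silyl transfer to give 11. CF3CO2H then removes the silyl group, the freed C2–OH adds 6-endo-trig to the methoxy-bearing enone carbon (new O1–C6 bond, the later O1–C8a) and methanol is expelled, so ring C closes as a six-membered vinylogous ester by addition–elimination. The closest known reaction type is the catalytic asymmetric hetero-Diels–Alder reaction of aryl aldehydes with 1-alkoxy-3-silyloxybutadienes under BINOL–Ti(OiPr)4. C2 is the only new stereocentre and is controlled by the ligand, the (S)-binaphtholate shielding the Re face so that the diene reaches the Si face and gives (2S). Regiochemistry follows from the polarisation of the diene, and chemoselectivity from the formyl group being the only reactive carbonyl, since the chromone C4=O is a vinylogous ester crowded by 3-OAr and 5-OBn. No base or phenoxide is present, so the benzylic C2–O bond is not exposed to retro-oxa-Michael scrambling.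

Step 7
Reactants: 12 (S)-2-ArK-2,3-dihydro-4H-pyran-4-one
Product: 14 (S)-2-ArK-5-(phenylthio)-2,3-dihydro-4H-pyran-4-one, via chlorosulfide adduct 13 (not isolated)
Conditions: PhSH, NCS, CH2Cl2, 0 °C; add 12, −78 to 0 °C; then Et3N, 0 °C
Reagents that add atoms: benzenesulfenyl chloride, SMILES ClSc1ccccc1 (made in the flask from thiophenol, SMILES Sc1ccccc1, and N-chlorosuccinimide, SMILES O=C1CCC(=O)N1Cl)
Why: Electrophilic α-sulfenylation of an enone by addition–elimination, in which the O1 lone pair directs sulfur to C5, Et3N removes HCl from 13 without touching C3–H, and in the absence of a Lewis acid the acyl-deactivated benzyloxyarenes should not compete.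

Step 8
Reactants: 14 (S)-2-ArK-5-(phenylthio)-2,3-dihydro-4H-pyran-4-one
Product: 15 (2S)-2-ArK-5-(phenylsulfinyl)-2,3-dihydro-4H-pyran-4-one (both sulfur epimers)
Conditions: mCPBA (1.0 equiv), CH2Cl2, −78 to −20 °C
Reagents that add atoms: mCPBA, SMILES O=C(OO)c1cccc(Cl)c1
Why: Chemoselective sulfide-to-sulfoxide oxidation with one equivalent of peracid, sulfur being far more nucleophilic than the acceptor-substituted C=C bonds, and the configuration at sulfur is irrelevant because the group is expelled later.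

Step 9
Reactants: 16 methyl acetoacetate
Product: 17 methyl 3-(trimethylsilyloxy)but-2-enoate
Conditions: Me3SiCl, Et3N, hexane, rt
Reagents that add atoms: chlorotrimethylsilane, SMILES C[Si](C)(C)Cl
Why: O-silylation of the enol of a β-keto ester under soft enolisation.

Step 10
Reactants: 17 methyl 3-(trimethylsilyloxy)but-2-enoate
Product: 18 1-methoxy-1,3-bis(trimethylsilyloxy)buta-1,3-diene
Conditions: LiN(iPr)2, THF, −78 °C; then Me3SiCl, −78 °C to rt
Reagents that add atoms: chlorotrimethylsilane, SMILES C[Si](C)(C)Cl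
Why: γ-Deprotonation to the extended dienolate followed by O-silylation is the standard preparation of this 1,3-dioxygenated ketene-acetal diene.

Step 11
Reactants: 15 (2S)-2-ArK-5-(phenylsulfinyl)-2,3-dihydro-4H-pyran-4-one; 18 1-methoxy-1,3-bis(trimethylsilyloxy)buta-1,3-diene
Product: 22 (S)-2-ArK-5,7-dihydroxychroman-4-one, via cycloadduct 19 (not isolated), via dienyl ketal 20 (not isolated), via bis-silyl ether 21 (not isolated)
Conditions: 18 (3 equiv), toluene, rt to 90 °C; then 1 M HCl, THF, 0 °C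
Reagents that add atoms: none
Why: Proposed new method: the keto and sulfinyl groups on pyranone C5 lower the LUMO of the donor-deactivated C5=C6 bond and polarise it, so the CH2 terminus of 18 bonds to C6 (future C8–C8a) and the ketene-acetal carbon closes on C5 (future C4a–C5), concertedly or through a zwitterion that collapses to the same six-membered ring; in cis-fused 19 the sulfinyl group and C8a–H are syn, so thermal syn-elimination of PhSOH gives 20 under neutral conditions, 1,4-loss of methanol aromatises it to 21 and dilute acid strips the silyl groups, while the transient stereocentres vanish and C2 is never exposed to base; the closest known reaction types are the Diels–Alder/aromatisation of 3-sulfinyl- and 3-acylchromones and of haloquinones with 1,3-dioxygenated siloxydienes.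

Step 12
Reactants: 22 (S)-2-ArK-5,7-dihydroxychroman-4-one
Product: 23 (S)-3-[4-(5,7-dihydroxy-4-oxochroman-2-yl)phenoxy]-5,7-dihydroxy-2-(4-hydroxyphenyl)-4H-chromen-4-one (target)
Conditions: H2 (1 atm), Pd/C (10 wt%), EtOAc/THF, rt
Reagents that add atoms: none
Why: Catalytic hydrogenolysis of aryl benzyl ethers under neutral conditions, which should run faster than cleavage of the cyclic benzylic C2–O1 bond or reduction of the tetrasubstituted chromone alkene and leaves C2 configurationally intact.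

Compound list
1 | 2,4,6-trihydroxyacetophenone | CC(=O)c1c(O)cc(O)cc1O | starting material
2 | 1-[2,4-bis(benzyloxy)-6-hydroxyphenyl]ethanone | CC(=O)c1c(O)cc(OCc2ccccc2)cc1OCc1ccccc1 | intermediate
3 | 4-(benzyloxy)benzaldehyde | O=Cc1ccc(OCc2ccccc2)cc1 | starting material
4 | (E)-1-[2,4-bis(benzyloxy)-6-hydroxyphenyl]-3-[4-(benzyloxy)phenyl]prop-2-en-1-one | O=C(/C=C/c1ccc(OCc2ccccc2)cc1)c1c(O)cc(OCc2ccccc2)cc1OCc1ccccc1 | intermediate
5 | 5,7-bis(benzyloxy)-2-[4-(benzyloxy)phenyl]-4H-chromen-4-one | O=c1cc(-c2ccc(OCc3ccccc3)cc2)oc2cc(OCc3ccccc3)cc(OCc3ccccc3)c12 | intermediate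
6 | 2,3-epoxide of 5 (racemic, not isolated) | O=C1C2OC2(c2ccc(OCc3ccccc3)cc2)Oc2cc(OCc3ccccc3)cc(OCc3ccccc3)c21 | intermediate
7 | 5,7-bis(benzyloxy)-2-[4-(benzyloxy)phenyl]-3-hydroxy-4H-chromen-4-one | O=c1c(O)c(-c2ccc(OCc3ccccc3)cc2)oc2cc(OCc3ccccc3)cc(OCc3ccccc3)c12 | intermediate
8 | 4-fluorobenzaldehyde | O=Cc1ccc(F)cc1 | starting material
9 | 4-{[5,7-bis(benzyloxy)-2-[4-(benzyloxy)phenyl]-4-oxo-4H-chromen-3-yl]oxy}benzaldehyde | O=Cc1ccc(Oc2c(-c3ccc(OCc4ccccc4)cc3)oc3cc(OCc4ccccc4)cc(OCc4ccccc4)c3c2=O)cc1 | intermediate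
10 | (E)-1-methoxy-3-(trimethylsilyloxy)buta-1,3-diene | CO/C=C/C(=C)O[Si](C)(C)C | starting material
11 | (S,E)-5-ArK-1-methoxy-5-(trimethylsilyloxy)pent-1-en-3-one (not isolated) | CO/C=C/C(=O)C[C@@H](c1ccc(Oc2c(-c3ccc(OCc4ccccc4)cc3)oc3cc(OCc4ccccc4)cc(OCc4ccccc4)c3c2=O)cc1)O[Si](C)(C)C | intermediate
12 | (S)-2-ArK-2,3-dihydro-4H-pyran-4-one | O=C1C[C@@H](c2ccc(Oc3c(-c4ccc(OCc5ccccc5)cc4)oc4cc(OCc5ccccc5)cc(OCc5ccccc5)c4c3=O)cc2)OC=C1 | intermediate
13 | (2S)-2-ArK-6-chloro-5-(phenylthio)tetrahydro-4H-pyran-4-one (C5/C6 isomers, not isolated) | O=C1C[C@@H](c2ccc(Oc3c(-c4ccc(OCc5ccccc5)cc4)oc4cc(OCc5ccccc5)cc(OCc5ccccc5)c4c3=O)cc2)OC(Cl)C1Sc1ccccc1 | intermediate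
14 | (S)-2-ArK-5-(phenylthio)-2,3-dihydro-4H-pyran-4-one | O=C1C[C@@H](c2ccc(Oc3c(-c4ccc(OCc5ccccc5)cc4)oc4cc(OCc5ccccc5)cc(OCc5ccccc5)c4c3=O)cc2)OC=C1Sc1ccccc1 | intermediate
15 | (2S)-2-ArK-5-(phenylsulfinyl)-2,3-dihydro-4H-pyran-4-one (both sulfur epimers) | O=C1C[C@@H](c2ccc(Oc3c(-c4ccc(OCc5ccccc5)cc4)oc4cc(OCc5ccccc5)cc(OCc5ccccc5)c4c3=O)cc2)OC=C1S(=O)c1ccccc1 | intermediate
16 | methyl acetoacetate | COC(=O)CC(C)=O | starting material
17 | methyl 3-(trimethylsilyloxy)but-2-enoate | COC(=O)C=C(C)O[Si](C)(C)C | intermediate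
18 | 1-methoxy-1,3-bis(trimethylsilyloxy)buta-1,3-diene | COC(=CC(=C)O[Si](C)(C)C)O[Si](C)(C)C | intermediate
19 | (2S)-2-ArK-5-methoxy-4a-(phenylsulfinyl)-5,7-bis(trimethylsilyloxy)-2,3,4a,5,8,8a-hexahydro-4H-chromen-4-one (cis-fused, isomers at the transient centres, not isolated) | O=C1C[C@@H](c2ccc(Oc3c(-c4ccc(OCc5ccccc5)cc4)oc4cc(OCc5ccccc5)cc(OCc5ccccc5)c4c3=O)cc2)OC2CC(O[Si](C)(C)C)=CC(OC)(O[Si](C)(C)C)C12S(=O)c1ccccc1 | intermediate
20 | (2S)-2-ArK-5-methoxy-5,7-bis(trimethylsilyloxy)-2,3,5,8-tetrahydro-4H-chromen-4-one (not isolated) | O=C1C[C@@H](c2ccc(Oc3c(-c4ccc(OCc5ccccc5)cc4)oc4cc(OCc5ccccc5)cc(OCc5ccccc5)c4c3=O)cc2)OC2=C1C(OC)(O[Si](C)(C)C)C=C(O[Si](C)(C)C)C2 | intermediate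
21 | (S)-2-ArK-5,7-bis(trimethylsilyloxy)chroman-4-one (not isolated) | O=C1C[C@@H](c2ccc(Oc3c(-c4ccc(OCc5ccccc5)cc4)oc4cc(OCc5ccccc5)cc(OCc5ccccc5)c4c3=O)cc2)Oc2cc(O[Si](C)(C)C)cc(O[Si](C)(C)C)c21 | intermediate
22 | (S)-2-ArK-5,7-dihydroxychroman-4-one | O=C1C[C@@H](c2ccc(Oc3c(-c4ccc(OCc5ccccc5)cc4)oc4cc(OCc5ccccc5)cc(OCc5ccccc5)c4c3=O)cc2)Oc2cc(O)cc(O)c21 | intermediate
23 | (S)-3-[4-(5,7-dihydroxy-4-oxochroman-2-yl)phenoxy]-5,7-dihydroxy-2-(4-hydroxyphenyl)-4H-chromen-4-one | O=C1C[C@@H](c2ccc(Oc3c(-c4ccc(O)cc4)oc4cc(O)cc(O)c4c3=O)cc2)Oc2cc(O)cc(O)c21 | target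

Total step count: 12. Longest linear sequence: 10 (steps 1–8, 11, 12).

Steps most likely to fail

1. Step 11. The reaction may stop after the first C–C bond, through Michael-type addition followed by silyl transfer instead of ring closure. Alternatively, the ketene acetal may silylate the sulfoxide oxygen and divert the dienophile into Pummerer-type chemistry, so that ring A is not closed.
Fallback: this uses known chemistry only, brings ring A in as an arene and takes the stereocentre from the same cycloaddition. It sets out from 9 and 10 and comes back at 22.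
- Step 6 is run with (R)-BINOL and should give, through the (R)-aldol adduct F1, the (R)-dihydropyranone F2.
- Lemieux–Johnson cleavage of the disubstituted C5=C6 bond (OsO4 cat., NaIO4, THF/H2O) should give (R)-3-ArK-3-(formyloxy)propanoic acid F3. The tetrasubstituted chromone alkene is left alone.
- Aqueous NaHCO3/MeOH removes the formate to give (R)-3-ArK-3-hydroxypropanoic acid F4.
- Coupling with MeNHOMe·HCl (EDC, N-methylmorpholine) gives the N-methoxy-N-methylamide F5.
- Separately, 1,3,5-tris(methoxymethoxy)benzene F6 (phloroglucinol, MOMCl, iPr2NEt) is lithiated with nBuLi (THF, 0 °C) to 2,4,6-tris(methoxymethoxy)phenyllithium F7.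
- F7 is added in excess to F5 at −78 °C to give the (R)-β-hydroxy ketone F8. The crowded chromone carbonyl is expected to be outcompeted by the amide.
- Dilute HCl in MeOH at rt removes the acetals to give the (R)-2',4',6'-trihydroxy-β-hydroxydihydrochalcone F9.
- Intramolecular Mitsunobu etherification (PPh3, DIAD, THF, 0 °C, high dilution) closes O1–C2 with inversion to give 22.

2. Step 7. Chemoselectivity may be lost if the electrophilic sulfur attacks C6 or C8 of the 5,7-bis(benzyloxy)chromone ring in competition with pyranone C5.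
Fallback: the sulfur is put on the four-carbon unit before the cycloaddition, where no arene can compete. It sets out from 9 and comes back at 14.
- Commercial (E)-4-methoxybut-3-en-2-one is sulfenylated with PhSCl/Et3N to 4-methoxy-3-(phenylthio)but-3-en-2-one F10.
- Me3SiOTf/Et3N converts F10 into 1-methoxy-2-(phenylthio)-3-(trimethylsilyloxy)buta-1,3-diene F11.
- F11 is combined with 9 under the catalyst of step 6. The reacting CH2 terminus is remote from the new substituent.
- This should give the (S)-aldol adduct F12, which CF3CO2H closes directly to 14.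

3. Step 6. The chromone carbonyl and its flanking ether oxygens may sequester titanium. Turnover would then slow, and an unselective background reaction would erode facial selectivity.
Fallback: activation is switched from a Lewis acid to hydrogen-bond catalysis with a more reactive diene. It sets out from 9 and comes back at 12.
- 9 and commercial (E)-3-(tert-butyldimethylsilyloxy)-N,N-dimethylbuta-1,3-dien-1-amine are combined with tetra(1-naphthyl)-TADDOL (20 mol%, antipode chosen for 2S) in toluene at −40 °C.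
- This should give the aminal cycloadduct F13.
- Acetyl chloride (CH2Cl2/toluene, −78 °C) converts F13 into 12.

Further compounds
F1 | step 11 | (R,E)-5-ArK-1-methoxy-5-(trimethylsilyloxy)pent-1-en-3-one | CO/C=C/C(=O)C[C@H](c1ccc(Oc2c(-c3ccc(OCc4ccccc4)cc3)oc3cc(OCc4ccccc4)cc(OCc4ccccc4)c3c2=O)cc1)O[Si](C)(C)C
F2 | step 11 | (R)-2-ArK-2,3-dihydro-4H-pyran-4-one | O=C1C[C@H](c2ccc(Oc3c(-c4ccc(OCc5ccccc5)cc4)oc4cc(OCc5ccccc5)cc(OCc5ccccc5)c4c3=O)cc2)OC=C1
F3 | step 11 | (R)-3-ArK-3-(formyloxy)propanoic acid | OC(=O)C[C@H](c1ccc(Oc2c(-c3ccc(OCc4ccccc4)cc3)oc3cc(OCc4ccccc4)cc(OCc4ccccc4)c3c2=O)cc1)OC=O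
F4 | step 11 | (R)-3-ArK-3-hydroxypropanoic acid | OC(=O)C[C@H](c1ccc(Oc2c(-c3ccc(OCc4ccccc4)cc3)oc3cc(OCc4ccccc4)cc(OCc4ccccc4)c3c2=O)cc1)O
F5 | step 11 | (R)-3-ArK-3-hydroxy-N-methoxy-N-methylpropanamide | CON(C)C(=O)C[C@H](c1ccc(Oc2c(-c3ccc(OCc4ccccc4)cc3)oc3cc(OCc4ccccc4)cc(OCc4ccccc4)c3c2=O)cc1)O
F6 | step 11 | 1,3,5-tris(methoxymethoxy)benzene | COCOc1cc(OCOC)cc(OCOC)c1
F7 | step 11 | 2,4,6-tris(methoxymethoxy)phenyllithium | [Li]c1c(OCOC)cc(OCOC)cc1OCOC
F8 | step 11 | (R)-3-ArK-3-hydroxy-1-[2,4,6-tris(methoxymethoxy)phenyl]propan-1-one | O=C(C[C@H](c1ccc(Oc2c(-c3ccc(OCc4ccccc4)cc3)oc3cc(OCc4ccccc4)cc(OCc4ccccc4)c3c2=O)cc1)O)c1c(OCOC)cc(OCOC)cc1OCOC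
F9 | step 11 | (R)-3-ArK-3-hydroxy-1-(2,4,6-trihydroxyphenyl)propan-1-one | O=C(C[C@H](c1ccc(Oc2c(-c3ccc(OCc4ccccc4)cc3)oc3cc(OCc4ccccc4)cc(OCc4ccccc4)c3c2=O)cc1)O)c1c(O)cc(O)cc1O
F10 | step 7 | 4-methoxy-3-(phenylthio)but-3-en-2-one | COC=C(Sc1ccccc1)C(C)=O
F11 | step 7 | 1-methoxy-2-(phenylthio)-3-(trimethylsilyloxy)buta-1,3-diene | COC=C(Sc1ccccc1)C(=C)O[Si](C)(C)C
F12 | step 7 | (S)-5-ArK-1-methoxy-2-(phenylthio)-5-(trimethylsilyloxy)pent-1-en-3-one | COC=C(Sc1ccccc1)C(=O)C[C@@H](c1ccc(Oc2c(-c3ccc(OCc4ccccc4)cc3)oc3cc(OCc4ccccc4)cc(OCc4ccccc4)c3c2=O)cc1)O[Si](C)(C)C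
F13 | step 6 | (2S)-2-ArK-4-(tert-butyldimethylsilyloxy)-6-(dimethylamino)-3,6-dihydro-2H-pyran | CN(C)C1C=C(O[Si](C)(C)C(C)(C)C)C[C@@H](c2ccc(Oc3c(-c4ccc(OCc5ccccc5)cc4)oc4cc(OCc5ccccc5)cc(OCc5ccccc5)c4c3=O)cc2)O1
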